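## The problem

The target 26 is a 2-hydroxy-5-methoxy-1,4-benzoquinone whose C3' carries a methylene, C11, attached to the quaternary carbon C9 of a rearranged drimane bicycle (ring A = C1–C5 and C10, ring B = C5–C10, quinone atoms primed). The two carbocycles share the tetrasubstituted C5=C10 double bond, flanked by the gem-dimethyl carbon C4 on one side and by C9 on the other, so every bond to the olefin ends at a hindered carbon. There are only two stereocentres, C8 (S, a secondary methyl) and C9 (R, methyl and C11), with the two methyl groups cis. Neither can be epimerised later, so the natural order is C8 first, by a catalyst, and then C9 under the control of C8 on a ring. C11 is neopentyl, which rules out displacement chemistry and makes carbonyl addition followed by deoxygenation the practical way to attach the arene. The hydroxyquinone is sensitive to base, nucleophiles and reductants, and its tetramethoxyarene precursor is oxidised more easily than anything else in the molecule, so the aromatic ring has to arrive after any oxidative skeleton-building step and the quinone is unveiled last. The C5=C10 olefin is one protonation away from C10 and C5 cations that rearrange by hydride and methyl shifts, so strong acid is to be avoided once it is in place. The feature that invites the key step is that C4 is bonded to C5 of this olefin: a tertiary C4 cation, released from a 2,2-dimethyl carboxylic acid by loss of CO2 and two electrons, can attack C5 of a ring B cyclohexene that already holds C8 and C9, close ring A, and return the double bond to C5=C10 by loss of the C5 proton.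

## Retrosynthesis

**Quinone last.** The hydroxyquinone 26 is traced to the 2',5'-dimethoxyquinone 25 by hydrolysis of the C2' vinylogous ester, and 25 to the tetramethoxyarene 24 by oxidative demethylation. No carbon–carbon bond is cut. The gain is that 24 is a robust arene that carries all four quinone oxygens in masked form and derives from a commercial, symmetric building block. Building the quinone ring from smaller pieces would tell the two oxygens apart more cleanly but costs more steps. The forward steps must oxidise the arene without touching the olefin, and must hydrolyse the methoxy group next to the side chain and not the one next to C6'–H.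

**C11–C3' bond.** Because C11 is neopentyl, alkylation of an aryl nucleophile is not an option. The bond is made by adding the aryllithium 20, from 1,2,4,5-tetramethoxybenzene 19, to the aldehyde 18. The extra oxygen of the carbinol 21 is removed through the sodium xanthate 22 and the xanthate 23. Aldehyde 18 has no α-hydrogen, so it cannot enolise or epimerise. A radical deoxygenation is preferred to an ionic one because a cation at C11 next to C9 would invite a 1,2-shift. The cut divides the target into a C15 bicycle and a C6 arene.

**Oxidation level at C11.** Aldehyde 18 is taken back to alcohol 17 and its silyl ether 16. C11 passes through ring formation as a protected alcohol because neither the arene of 24 nor a free aldehyde would be a safe passenger at an anode or in the enolate and organometallic steps before it.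

**Ring A (key disconnection).** In 16 the C4–C5 bond is cut, opening ring A to the monocyclic acid 15. Cuts through ring B (C9–C10 or C5–C6) would force the quaternary stereocentre to be made during ring closure. This cut leaves both stereocentres on a simple cyclohexene that is made early, and detaches only an achiral chain. The precursor has one ring less and no tetrasubstituted olefin. A C4 cation could also be reached by protonating a side-chain olefin, but the acid that starts that reaction can also protonate the ring olefin and, later, the product. Decarboxylation at an anode places the charge at C4 only and works in a buffered medium. The forward reaction has to close in the 6-endo mode, lose the proton from C5 and not from C1, and avoid 1,2-shifts at the C10 cation.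

**C1–C10 bond.** Acid 15 comes from ester 14, which is cut between sp2 C10 and sp3 C1 into the enol triflate 8 and the alkylzinc 13. The triflate can only form toward C5, because the other α-carbon is quaternary, so the olefin position is fixed without any selectivity question. Adding a chain organometallic to the ketone and dehydrating would leave the olefin position open and is incompatible with the ester. Reagent 13 comes from bromide 12, made in one alkylation from ethyl isobutyrate 9 and 1,3-dibromopropane 10 through the ester enolate 11.

**Ring B stereocentres.** Triflate 8 derives, through the potassium enolate 7, from ketone 6 and its alcohol 5. In 5 the C9–C11 bond and the C8–methyl bond are cut, leading back through the lithium enolate 4, the silyl enol ether 3 and the aluminium enolate 2 to 2-methylcyclohex-2-en-1-one 1. A catalytic asymmetric conjugate methylation sets C8. The one-carbon electrophile then enters the enolate trans to the new methyl group and sets C9. Isolating 3 between the two events allows the enantiomeric purity to be checked and the enolate to be regenerated free of copper and aluminium salts.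

## Roads not taken

**Alternative 1:** The cut runs through ring B at C7–C8 and C9–C10 and divides the bicycle into the diene 6,6-dimethyl-1-vinylcyclohex-1-ene A1 and tiglaldehyde A2. A chiral oxazaborolidinium Lewis acid (a B-aryl oxazaborolidine protonated by HN(SO2CF3)2) would join them in a Diels–Alder reaction to the aldehyde A3, with C11 already at the aldehyde oxidation level.
- Merits: ring B, both stereocentres and C11 arrive in one step. The cis relation of the two methyl groups follows from the E geometry of A2 and is therefore secure. The route to the arene coupling is several steps shorter, and in convergence this road is better than the chosen one.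
- Weak points: A2 is an α,β-disubstituted enal, a sluggish dienophile that has to create a quaternary centre against a diene whose reacting terminus is a ring carbon. Enantiofacial control is open for this pairing. A3 carries C5=C6 and a hydrogen at C10, so the olefin must afterwards be moved to C5=C10, which means passing through the cationic or allylic manifold from which hydride and methyl shifts start.
- Comparison: the chosen plan is longer, but it forms the olefin in its final place under buffered conditions and sets C8 and C9 by two steps of established selectivity.

**Alternative 2:** Nothing in the bicycle is cut. The quinone ring is disconnected at C1'–C6' and traced to the 4-hydroxy-4-(2-methoxyvinyl)cyclobutenone A4, itself assembled by two carbonyl additions to a squaric ester. Heating A4 would open the four-membered ring to a dienylketene, which closes by a 6π electrocyclisation and tautomerises to the hydroquinone A5.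
- Merits: the tert-butyl and methyl ethers of A5 mark the future hydroxyl and methoxyl unambiguously, so the question of which methoxy group is hydrolysed in step 15 does not arise. In this respect it is better than the chosen end game.
- Weak points: it leaves the construction of the bicycle unsolved. It needs the C11 fragment as a neopentyl carbanion next to a quaternary centre. It spends four or five steps on a ring that a commercial arene delivers complete.
- Comparison: the chosen plan has the shorter arene route and accepts the hydrolysis selectivity as a risk with a fallback.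

**Alternative 3:** The cut is at C9–C10 and opens ring B. The precursor A6 is a ring A enol triflate (triflate on C10, double bond C5=C10) whose C5 bears a chain ending in the trisubstituted olefin C9=C11 with the tetramethoxyaryl group on C11. Zerovalent palladium (from Pd(OAc)2 and a bisphosphine) would insert into the C10–O bond and add across C9=C11 in the 6-exo mode. Since the C11–Pd intermediate has no β-hydrogen, HCO2Na would reduce it to A7, which is identical with compound 24.
- Merits: the olefin position is fixed by the triflate and never moves. The arene is carried in from the start, so the late addition to a neopentyl aldehyde and the deoxygenation disappear. The end game is about five steps shorter, which is a real advantage.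
- Weak points: the quaternary stereocentre C9 is created in the ring closure under the influence of the acyclic C8 centre alone, for which no strong bias can be claimed. The inserting olefin is trisubstituted and carries a 2,6-dimethoxyaryl group. A6 requires enolisation of a 2-alkyl-3,3-dimethylcyclohexanone toward its more hindered α-carbon.
- Comparison: the chosen plan sets C9 on a six-membered ring, trans to an existing methyl group, and pays for that security with a longer end game.

Key step: step 8

Assumptions and conventions:
- Of the two antipodes of the phosphoramidite ligand in step 1, the one whose copper complex gives the 3S centre is used; the sense of induction is to be confirmed on 3.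
- Compounds 21–23 are carried as mixtures of both configurations at C11, which becomes CH2 in 24.
- The CIP label of the quaternary carbon changes along the route (S in 5–8, R from 14 on) only because substituent priorities change; the centre is never touched after step 2.

## Route

Step 1
Reactants: 1 2-methylcyclohex-2-en-1-one
Product: 3 trimethyl{[(3S)-2,3-dimethylcyclohex-1-en-1-yl]oxy}silane, via aluminium enolate 2 (not isolated)
Conditions: AlMe3, copper thiophene-2-carboxylate CuO2C(C4H3S) (2 mol %), BINOL-derived bis(1-phenylethyl)amine phosphoramidite (4 mol %), Et2O, −30 °C; then TMSOTf, −30 to 0 °C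
Reagents that add atoms: trimethylaluminium C[Al](C)C; trimethylsilyl trifluoromethanesulfonate C[Si](C)(C)OS(=O)(=O)C(F)(F)F
Why: Copper-catalysed asymmetric conjugate addition of a trialkylaluminium to an α-substituted cyclic enone, the Lewis-acidic aluminium activating the hindered enone and the chiral copper–phosphoramidite complex choosing the enone face, so that C8 is set as 3S; O-silylation of the aluminium enolate fixes the enolate regiochemistry for step 2.

Step 2
Reactants: 3 trimethyl{[(3S)-2,3-dimethylcyclohex-1-en-1-yl]oxy}silane
Product: 5 (2S,3S)-2-(hydroxymethyl)-2,3-dimethylcyclohexan-1-one, via lithium enolate 4 (not isolated)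
Conditions: MeLi, THF, 0 °C to rt; then monomeric CH2O (from cracked paraformaldehyde), −78 °C; aq NH4Cl
Reagents that add atoms: formaldehyde C=O
Why: Regiospecific lithium enolate generation from a silyl enol ether with MeLi, followed by aldol addition to monomeric formaldehyde; the C8 methyl group sits pseudoaxial to avoid allylic strain with the enolate methyl and shields one face, so the electrophile enters trans to it and C9 is set with the two methyl groups cis.

Step 3
Reactants: 5 (2S,3S)-2-(hydroxymethyl)-2,3-dimethylcyclohexan-1-one
Product: 6 (2S,3S)-2-{[(tert-butyldimethylsilyl)oxy]methyl}-2,3-dimethylcyclohexan-1-one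
Conditions: TBSCl, imidazole, DMF, rt
Reagents that add atoms: tert-butyldimethylsilyl chloride CC(C)(C)[Si](C)(C)Cl
Why: Standard silylation of a primary alcohol; the mild base avoids retro-aldol cleavage of the β-hydroxy ketone, and the silyl ether then blocks that pathway for good.

Step 4
Reactants: 6 (2S,3S)-2-{[(tert-butyldimethylsilyl)oxy]methyl}-2,3-dimethylcyclohexan-1-one
Product: 8 (5S,6S)-6-{[(tert-butyldimethylsilyl)oxy]methyl}-5,6-dimethylcyclohex-1-en-1-yl trifluoromethanesulfonate, via potassium enolate 7 (not isolated)
Conditions: KN(SiMe3)2, THF, −78 °C; then PhNTf2, −78 to 0 °C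
Reagents that add atoms: N-phenylbis(trifluoromethanesulfonimide) O=S(=O)(N(c1ccccc1)S(=O)(=O)C(F)(F)F)C(F)(F)F
Why: Enol triflate formation from a ketone enolate; deprotonation can only occur at C5 because the other α-carbon is quaternary, so the double bond is placed at C5=C10 without a regiochemical choice, and β-elimination of the silyloxy group is impossible for the same reason.

Step 5
Reactants: 9 ethyl 2-methylpropanoate (ethyl isobutyrate); 10 1,3-dibromopropane
Product: 12 ethyl 5-bromo-2,2-dimethylpentanoate, via ester lithium enolate 11 (not isolated)
Conditions: LiN(iPr)2, THF, −78 °C; then 10 (3 equiv), −78 °C to rt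
Reagents that add atoms: none
Why: Alkylation of an ester enolate with a primary dibromide used in excess to suppress double alkylation; the product has no α-hydrogen left and cannot react further.

Step 6
Reactants: 12 ethyl 5-bromo-2,2-dimethylpentanoate; 8 (5S,6S)-6-{[(tert-butyldimethylsilyl)oxy]methyl}-5,6-dimethylcyclohex-1-en-1-yl trifluoromethanesulfonate
Product: 14 ethyl 5-[(5S,6R)-6-{[(tert-butyldimethylsilyl)oxy]methyl}-5,6-dimethylcyclohex-1-en-1-yl]-2,2-dimethylpentanoate, via alkylzinc bromide 13 (not isolated)
Conditions: 12, Zn dust, LiCl, THF, 50 °C; then 8, PdCl2(dppf) (5 mol %), THF/N-methylpyrrolidone, 60 °C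
Reagents that add atoms: none
Why: Zinc insertion into a primary alkyl bromide tolerates the ester, and the Negishi coupling of the alkylzinc with an alkenyl triflate forms the sp2–sp3 C1–C10 bond; the wide-bite-angle bisphosphine favours reductive elimination over β-hydride elimination.

Step 7
Reactants: 14 ethyl 5-[(5S,6R)-6-{[(tert-butyldimethylsilyl)oxy]methyl}-5,6-dimethylcyclohex-1-en-1-yl]-2,2-dimethylpentanoate
Product: 15 5-[(5S,6R)-6-{[(tert-butyldimethylsilyl)oxy]methyl}-5,6-dimethylcyclohex-1-en-1-yl]-2,2-dimethylpentanoic acid
Conditions: KOH, EtOH/H2O, 80 °C; then 1 M HCl to pH 4, 0 °C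
Reagents that add atoms: potassium hydroxide [K+].[OH-]
Why: Saponification of a hindered α,α-dimethyl ester needs heat, which the neopentyl, hindered silyl ether should tolerate; no stereocentre is epimerisable.

Step 8
Reactants: 15 5-[(5S,6R)-6-{[(tert-butyldimethylsilyl)oxy]methyl}-5,6-dimethylcyclohex-1-en-1-yl]-2,2-dimethylpentanoic acid
Product: 16 tert-butyldimethyl{[(1R,2S)-1,2,5,5-tetramethyl-1,2,3,4,5,6,7,8-octahydronaphthalen-1-yl]methoxy}silane
Conditions: graphite anode, Pt cathode, undivided cell, constant current (about 2.5 F/mol), 2,4,6-collidine (3 equiv), nBu4NPF6 (0.1 M), CH2Cl2/(CF3)2CHOH 4:1, 3 Å molecular sieves, rt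
Reagents that add atoms: none
Why: Proposed new method: the carboxylate of 15 is oxidised at graphite, loses CO2 and gives the tertiary C4 radical, which on carbon is oxidised on to the C4 cation (the non-Kolbe, Hofer–Moest course that tertiary acids prefer); the closest known reaction types are the anodic decarboxylation of tertiary acids to cations that are captured by alcohols and the acid-initiated closure of a tertiary cation onto a trisubstituted olefin in cyclogeranyl-type cyclisations, which have not been combined on a substrate of this kind. The cation attacks C5 of the ring B olefin through a chair-like transition state, so ring A closes in the 6-endo mode and the charge arrives at tertiary C10; a radical that cyclises before its second oxidation reaches the same C10 cation after oxidation, so both courses converge. 5-exo attack at C10 is disfavoured because it would join the new quaternary C4 to a spiro carbon next to quaternary C9 and leave only a secondary cation or radical at C5. Collidine then removes the C5 proton, whose bond lies nearly parallel to the empty orbital at C10 in the bicyclic cation, and the most substituted olefin C5=C10 results; no stereocentre is formed, and C8 and C9 are spectators. Three selectivities are needed: ring closure has to outrun capture or proton loss at C4, which the non-nucleophilic, cation-stabilising fluoroalcohol medium and the absence of methanol or acetonitrile favour; the proton has to leave from C5 and not from C1, which rests on the Zaitsev preference and the alignment of the ring-fusion hydrogen; and 1,2-shifts from C9 to C10 have to stay slow, which the inductively withdrawing CH2OSi group on C9 and the base present throughout favour. Because the cation is made by electron transfer and not by protonation, no acid able to re-ionise the product olefin is present, and the carboxylate is oxidised before the trisubstituted olefin or the silyl ether.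

Step 9
Reactants: 16 tert-butyldimethyl{[(1R,2S)-1,2,5,5-tetramethyl-1,2,3,4,5,6,7,8-octahydronaphthalen-1-yl]methoxy}silane
Product: 17 [(1R,2S)-1,2,5,5-tetramethyl-1,2,3,4,5,6,7,8-octahydronaphthalen-1-yl]methanol
Conditions: nBu4NF, THF, 50 °C
Reagents that add atoms: none
Why: Fluoride cleavage of a silyl ether; warming compensates for the neopentyl position, and the neutral conditions leave the tetrasubstituted olefin untouched.

Step 10
Reactants: 17 [(1R,2S)-1,2,5,5-tetramethyl-1,2,3,4,5,6,7,8-octahydronaphthalen-1-yl]methanol
Product: 18 (1R,2S)-1,2,5,5-tetramethyl-1,2,3,4,5,6,7,8-octahydronaphthalene-1-carbaldehyde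
Conditions: Dess–Martin periodinane, NaHCO3, CH2Cl2, 0 °C to rt
Reagents that add atoms: none
Why: Dess–Martin oxidation of a hindered primary alcohol under buffered, non-acidic conditions; the aldehyde has no α-hydrogen, so neither epimerisation nor migration of the β,γ-olefin into conjugation can occur.

Step 11
Reactants: 18 (1R,2S)-1,2,5,5-tetramethyl-1,2,3,4,5,6,7,8-octahydronaphthalene-1-carbaldehyde; 19 1,2,4,5-tetramethoxybenzene
Product: 21 [(1R,2S)-1,2,5,5-tetramethyl-1,2,3,4,5,6,7,8-octahydronaphthalen-1-yl](2,3,5,6-tetramethoxyphenyl)methanol (both C11 epimers), via aryllithium 20 (not isolated)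
Conditions: 19, nBuLi, TMEDA, THF, 0 °C; then 18, −78 to 0 °C
Reagents that add atoms: none
Why: Directed ortho-lithiation between two methoxy groups gives a single aryllithium from the symmetric arene, and its 1,2-addition to a non-enolisable aldehyde cannot be diverted into enolisation; the configuration at C11 is irrelevant.

Step 12
Reactants: 21 [(1R,2S)-1,2,5,5-tetramethyl-1,2,3,4,5,6,7,8-octahydronaphthalen-1-yl](2,3,5,6-tetramethoxyphenyl)methanol
Product: 23 S-methyl O-{[(1R,2S)-1,2,5,5-tetramethyl-1,2,3,4,5,6,7,8-octahydronaphthalen-1-yl](2,3,5,6-tetramethoxyphenyl)methyl} carbonodithioate, via sodium xanthate 22 (not isolated)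
Conditions: NaN(SiMe3)2, THF, −78 °C; CS2, −78 to 0 °C; MeI, 0 °C to rt
Reagents that add atoms: carbon disulfide S=C=S; iodomethane CI
Why: Xanthate formation from an alkoxide, carbon disulfide and methyl iodide; the carbinol carbon has no β-hydrogen (C9 is quaternary), so Chugaev elimination is not possible.

Step 13
Reactants: 23 S-methyl O-{[(1R,2S)-1,2,5,5-tetramethyl-1,2,3,4,5,6,7,8-octahydronaphthalen-1-yl](2,3,5,6-tetramethoxyphenyl)methyl} carbonodithioate
Product: 24 1,2,4,5-tetramethoxy-3-{[(1R,2S)-1,2,5,5-tetramethyl-1,2,3,4,5,6,7,8-octahydronaphthalen-1-yl]methyl}benzene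
Conditions: nBu3SnH, AIBN (cat.), toluene, 100 °C
Reagents that add atoms: none
Why: Barton–McCombie deoxygenation through a benzylic radical that is reduced by the tin hydride; no cation is formed, so the quaternary C9 and the olefin are not exposed to 1,2-shifts, and rearrangement of the benzylic radical to a tertiary alkyl radical would be uphill.

Step 14
Reactants: 24 1,2,4,5-tetramethoxy-3-{[(1R,2S)-1,2,5,5-tetramethyl-1,2,3,4,5,6,7,8-octahydronaphthalen-1-yl]methyl}benzene
Product: 25 2,5-dimethoxy-3-{[(1R,2S)-1,2,5,5-tetramethyl-1,2,3,4,5,6,7,8-octahydronaphthalen-1-yl]methyl}cyclohexa-2,5-diene-1,4-dione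
Conditions: (NH4)2Ce(NO3)6 (2.5 equiv), MeCN/H2O, 0 °C
Reagents that add atoms: water O
Why: Oxidative demethylation of a para-dimethoxyarene by tetravalent cerium, the two carbonyl oxygens coming from water; the arene is oxidised far more easily than the tetrasubstituted olefin, so a small excess of oxidant at 0 °C should leave the olefin alone.

Step 15
Reactants: 25 2,5-dimethoxy-3-{[(1R,2S)-1,2,5,5-tetramethyl-1,2,3,4,5,6,7,8-octahydronaphthalen-1-yl]methyl}cyclohexa-2,5-diene-1,4-dione
Product: 26 2-hydroxy-5-methoxy-3-{[(1R,2S)-1,2,5,5-tetramethyl-1,2,3,4,5,6,7,8-octahydronaphthalen-1-yl]methyl}cyclohexa-2,5-diene-1,4-dione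
Conditions: KOH, MeOH/H2O, 0 °C to rt; then 1 M HCl
Reagents that add atoms: potassium hydroxide [K+].[OH-]
Why: Addition–elimination of hydroxide at a vinylogous ester; the C2' methoxy group, squeezed between a carbonyl and the bulky side chain, is twisted out of conjugation and its carbon is the more electrophilic, and the hydroxyquinone formed is deprotonated to a vinylogous carboxylate that resists a second hydrolysis.

## Compound list

1 | 2-methylcyclohex-2-en-1-one | CC1=CCCCC1=O | starting material
2 | dimethylaluminium (3S)-2,3-dimethylcyclohex-1-en-1-olate | C[C@H]1CCCC(O[Al](C)C)=C1C | intermediate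
3 | trimethyl{[(3S)-2,3-dimethylcyclohex-1-en-1-yl]oxy}silane | C[C@H]1CCCC(O[Si](C)(C)C)=C1C | intermediate
4 | lithium (3S)-2,3-dimethylcyclohex-1-en-1-olate | C[C@H]1CCCC(O[Li])=C1C | intermediate
5 | (2S,3S)-2-(hydroxymethyl)-2,3-dimethylcyclohexan-1-one | OC[C@@]1(C)C(=O)CCC[C@@H]1C | intermediate
6 | (2S,3S)-2-{[(tert-butyldimethylsilyl)oxy]methyl}-2,3-dimethylcyclohexan-1-one | CC(C)(C)[Si](C)(C)OC[C@@]1(C)C(=O)CCC[C@@H]1C | intermediate
7 | potassium (5S,6S)-6-{[(tert-butyldimethylsilyl)oxy]methyl}-5,6-dimethylcyclohex-1-en-1-olate | CC(C)(C)[Si](C)(C)OC[C@@]1(C)C(O[K])=CCC[C@@H]1C | intermediate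
8 | (5S,6S)-6-{[(tert-butyldimethylsilyl)oxy]methyl}-5,6-dimethylcyclohex-1-en-1-yl trifluoromethanesulfonate | CC(C)(C)[Si](C)(C)OC[C@@]1(C)C(OS(=O)(=O)C(F)(F)F)=CCC[C@@H]1C | intermediate
9 | ethyl 2-methylpropanoate (ethyl isobutyrate) | CCOC(=O)C(C)C | starting material
10 | 1,3-dibromopropane | BrCCCBr | starting material
11 | lithium 1-ethoxy-2-methylprop-1-en-1-olate (lithium enolate of 9) | CCOC(O[Li])=C(C)C | intermediate
12 | ethyl 5-bromo-2,2-dimethylpentanoate | CCOC(=O)C(C)(C)CCCBr | intermediate
13 | (5-ethoxy-4,4-dimethyl-5-oxopentyl)zinc bromide | CCOC(=O)C(C)(C)CCC[Zn]Br | intermediate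
14 | ethyl 5-[(5S,6R)-6-{[(tert-butyldimethylsilyl)oxy]methyl}-5,6-dimethylcyclohex-1-en-1-yl]-2,2-dimethylpentanoate | CC(C)(C)[Si](C)(C)OC[C@@]1(C)C(CCCC(C)(C)C(=O)OCC)=CCC[C@@H]1C | intermediate
15 | 5-[(5S,6R)-6-{[(tert-butyldimethylsilyl)oxy]methyl}-5,6-dimethylcyclohex-1-en-1-yl]-2,2-dimethylpentanoic acid | CC(C)(C)[Si](C)(C)OC[C@@]1(C)C(CCCC(C)(C)C(=O)O)=CCC[C@@H]1C | intermediate
16 | tert-butyldimethyl{[(1R,2S)-1,2,5,5-tetramethyl-1,2,3,4,5,6,7,8-octahydronaphthalen-1-yl]methoxy}silane | CC(C)(C)[Si](C)(C)OC[C@@]1(C)C2=C(CC[C@@H]1C)C(C)(C)CCC2 | intermediate
17 | [(1R,2S)-1,2,5,5-tetramethyl-1,2,3,4,5,6,7,8-octahydronaphthalen-1-yl]methanol | OC[C@@]1(C)C2=C(CC[C@@H]1C)C(C)(C)CCC2 | intermediate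
18 | (1R,2S)-1,2,5,5-tetramethyl-1,2,3,4,5,6,7,8-octahydronaphthalene-1-carbaldehyde | O=C[C@@]1(C)C2=C(CC[C@@H]1C)C(C)(C)CCC2 | intermediate
19 | 1,2,4,5-tetramethoxybenzene | COc1cc(OC)c(OC)cc1OC | starting material
20 | (2,3,5,6-tetramethoxyphenyl)lithium | [Li]c1c(OC)c(OC)cc(OC)c1OC | intermediate
21 | [(1R,2S)-1,2,5,5-tetramethyl-1,2,3,4,5,6,7,8-octahydronaphthalen-1-yl](2,3,5,6-tetramethoxyphenyl)methanol, both C11 epimers | COc1cc(OC)c(OC)c(C(O)[C@@]2(C)C3=C(CC[C@@H]2C)C(C)(C)CCC3)c1OC | intermediate
22 | sodium O-{[(1R,2S)-1,2,5,5-tetramethyl-1,2,3,4,5,6,7,8-octahydronaphthalen-1-yl](2,3,5,6-tetramethoxyphenyl)methyl} carbonodithioate, both C11 epimers | COc1cc(OC)c(OC)c(C(OC(=S)[S-])[C@@]2(C)C3=C(CC[C@@H]2C)C(C)(C)CCC3)c1OC.[Na+] | intermediate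
23 | S-methyl O-{[(1R,2S)-1,2,5,5-tetramethyl-1,2,3,4,5,6,7,8-octahydronaphthalen-1-yl](2,3,5,6-tetramethoxyphenyl)methyl} carbonodithioate, both C11 epimers | COc1cc(OC)c(OC)c(C(OC(=S)SC)[C@@]2(C)C3=C(CC[C@@H]2C)C(C)(C)CCC3)c1OC | intermediate
24 | 1,2,4,5-tetramethoxy-3-{[(1R,2S)-1,2,5,5-tetramethyl-1,2,3,4,5,6,7,8-octahydronaphthalen-1-yl]methyl}benzene | COc1cc(OC)c(OC)c(C[C@@]2(C)C3=C(CC[C@@H]2C)C(C)(C)CCC3)c1OC | intermediate
25 | 2,5-dimethoxy-3-{[(1R,2S)-1,2,5,5-tetramethyl-1,2,3,4,5,6,7,8-octahydronaphthalen-1-yl]methyl}cyclohexa-2,5-diene-1,4-dione | COC1=CC(=O)C(OC)=C(C[C@@]2(C)C3=C(CC[C@@H]2C)C(C)(C)CCC3)C1=O | intermediate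
26 | 2-hydroxy-5-methoxy-3-{[(1R,2S)-1,2,5,5-tetramethyl-1,2,3,4,5,6,7,8-octahydronaphthalen-1-yl]methyl}cyclohexa-2,5-diene-1,4-dione | COC1=CC(=O)C(O)=C(C[C@@]2(C)C3=C(CC[C@@H]2C)C(C)(C)CCC3)C1=O | target

## Step count and risks

Total step count: 15. Longest linear sequence: 14 steps (steps 1–4 and 6–15, from 1 to 26); step 5 is a one-step side branch.

**Step 8 (key step, proposed new method).** The most likely failures are processes that compete with ring closure or follow it:
- proton loss or solvent capture at the C4 cation before it reaches C5;
- proton loss from C1 instead of C5, giving the olefin isomer;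
- a hydride shift from C5 to C10 followed by methyl migration from C4;
- over-oxidation of the product, whose tetrasubstituted olefin is easier to oxidise than the olefin of 15, as conversion rises.

Fallback with known chemistry, setting out from enol triflate 8: a Negishi coupling under the conditions of step 6 with (4-methylpent-3-en-1-yl)zinc bromide F1, made from commercial 5-bromo-2-methylpent-2-ene and zinc, should give the diene tert-butyl{[(1R,6S)-1,6-dimethyl-2-(4-methylpent-3-en-1-yl)cyclohex-2-en-1-yl]methoxy}dimethylsilane F2. Protonation of its side-chain olefin with a strong acid at low temperature (ClSO3H in 2-nitropropane at −78 °C, or SnCl4 with a phenol as proton source in CH2Cl2) generates the same C4 cation and closes ring A in a classical cation–olefin cyclisation, coming back to the route at 16. This gives up the buffered medium, so the proton source must be kept at low temperature and quenched early to protect the product olefin.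

**Step 6.** Oxidative addition and transmetalation at a triflate flanked by the quaternary C9 may be slow, so that protodezincation of 13 or reduction of the triflate competes. Fallback, setting out from 8 and 9: allylation of the lithium enolate of 9 with allyl bromide gives ethyl 2,2-dimethylpent-4-enoate F3, and hydroboration with 9-borabicyclo[3.3.1]nonane gives ethyl 5-(9-borabicyclo[3.3.1]nonan-9-yl)-2,2-dimethylpentanoate F4. A B-alkyl Suzuki–Miyaura coupling of F4 with 8 (PdCl2(dppf), K3PO4, THF/DMF/H2O, 60 °C) comes back to the route at 14.

**Step 2.** The aldol addition creates a quaternary carbon and may revert (retro-aldol) or run on to a second hydroxymethylation, monomeric formaldehyde may polymerise before it reacts, and the facial selectivity trans to the C8 methyl may be incomplete. Fallback, setting out from 3: the lithium enolate released by MeLi is alkylated irreversibly with benzyl chloromethyl ether to (2S,3S)-2-[(benzyloxy)methyl]-2,3-dimethylcyclohexan-1-one F5, and hydrogenolysis (H2, Pd/C, EtOAc) comes back to the route at 5. The facial bias is the same; the gain is an irreversible C–C bond formation with a liquid electrophile.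

**Step 15.** Hydroxide may attack the other vinylogous ester carbon (C5', next to C6'–H) or add to C6', so that the regiochemistry of hydrolysis is lost. Fallback, setting out from 25: exhaustive hydrolysis (aq NaOH, then acid) gives 2,5-dihydroxy-3-{[(1R,2S)-1,2,5,5-tetramethyl-1,2,3,4,5,6,7,8-octahydronaphthalen-1-yl]methyl}cyclohexa-2,5-diene-1,4-dione F6. Acid-catalysed mono-methylation in MeOH (catalytic H2SO4, rt) is expected to esterify the less hindered vinylogous acid remote from the side chain and comes back to the route at 26.

## Further compounds

F1 | step 8 | (4-methylpent-3-en-1-yl)zinc bromide | CC(C)=CCC[Zn]Br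
F2 | step 8 | tert-butyl{[(1R,6S)-1,6-dimethyl-2-(4-methylpent-3-en-1-yl)cyclohex-2-en-1-yl]methoxy}dimethylsilane | CC(C)(C)[Si](C)(C)OC[C@@]1(C)C(CCC=C(C)C)=CCC[C@@H]1C
F3 | step 6 | ethyl 2,2-dimethylpent-4-enoate | CCOC(=O)C(C)(C)CC=C
F4 | step 6 | ethyl 5-(9-borabicyclo[3.3.1]nonan-9-yl)-2,2-dimethylpentanoate | CCOC(=O)C(C)(C)CCCB1C2CCCC1CCC2
F5 | step 2 | (2S,3S)-2-[(benzyloxy)methyl]-2,3-dimethylcyclohexan-1-one | c1ccccc1COC[C@@]1(C)C(=O)CCC[C@@H]1C
F6 | step 15 | 2,5-dihydroxy-3-{[(1R,2S)-1,2,5,5-tetramethyl-1,2,3,4,5,6,7,8-octahydronaphthalen-1-yl]methyl}cyclohexa-2,5-diene-1,4-dione | OC1=CC(=O)C(O)=C(C[C@@]2(C)C3=C(CC[C@@H]2C)C(C)(C)CCC3)C1=O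
A1 | alternative 1 | 6,6-dimethyl-1-vinylcyclohex-1-ene | C=CC1=CCCCC1(C)C
A2 | alternative 1 | (E)-2-methylbut-2-enal (tiglaldehyde) | C/C=C(\C)C=O
A3 | alternative 1 | (1R,2S)-1,2,5,5-tetramethyl-1,2,3,5,6,7,8,8a-octahydronaphthalene-1-carbaldehyde, exo-formyl adduct with C8a as in the SMILES | O=C[C@@]1(C)[C@@H]2CCCC(C)(C)C2=CC[C@@H]1C
A4 | alternative 2 | 3-tert-butoxy-4-hydroxy-4-(2-methoxyethenyl)-2-{[(1R,2S)-1,2,5,5-tetramethyl-1,2,3,4,5,6,7,8-octahydronaphthalen-1-yl]methyl}cyclobut-2-en-1-one | COC=CC1(O)C(OC(C)(C)C)=C(C[C@@]2(C)C3=C(CC[C@@H]2C)C(C)(C)CCC3)C1=O
A5 | alternative 2 | 3-tert-butoxy-5-methoxy-2-{[(1R,2S)-1,2,5,5-tetramethyl-1,2,3,4,5,6,7,8-octahydronaphthalen-1-yl]methyl}benzene-1,4-diol | COc1cc(O)c(OC(C)(C)C)c(C[C@@]2(C)C3=C(CC[C@@H]2C)C(C)(C)CCC3)c1O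
A6 | alternative 3 | 2-[(3S,4E)-3,4-dimethyl-5-(2,3,5,6-tetramethoxyphenyl)pent-4-en-1-yl]-3,3-dimethylcyclohex-1-en-1-yl trifluoromethanesulfonate | COc1cc(OC)c(OC)c(/C=C(\C)[C@@H](C)CCC2=C(OS(=O)(=O)C(F)(F)F)CCCC2(C)C)c1OC
A7 | alternative 3 | 1,2,4,5-tetramethoxy-3-{[(1R,2S)-1,2,5,5-tetramethyl-1,2,3,4,5,6,7,8-octahydronaphthalen-1-yl]methyl}benzene (identical with 24) | COc1cc(OC)c(OC)c(C[C@@]2(C)C3=C(CC[C@@H]2C)C(C)(C)CCC3)c1OC
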